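The readings stem from a simulated flask with constants of no real substance; the scatter is artificial.

J is the partner to follow here, because the blue and violet runs hold the same Q charge, 0.150 M, and differ in J.

| flask | Q | J | time |
|---|---|---|---|
| blue | 0.150 M | 0.375 M |  |
| red | 0.0600 M | 0.285 M |  |
| violet | 0.150 M | 0.560 M |  |
| grey | 0.150 M | 0.780 M | 170 h |

| blue run: time / h | blue run: [X] / M | red run: time / h | red run: [X] / M | violet run: time / h | violet run: [X] / M |
|---|---|---|---|---|---|
| 6.8 | 0.0015 | 6.8 | 0.0010 | 6.8 | 0.0021 |
| 15 | 0.0075 | 15 | 0.0037 | 15 | 0.0048 |
| 34 | 0.0151 | 34 | 0.0046 | 34 | 0.0194 |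
| 76 | 0.0318 | 76 | 0.0111 | 76 | 0.0429 |
| 170 | 0.0457 | 170 | 0.0197 | 170 | 0.0575 |

(scatter of a reading: 0.002 M)

- Overall: Q + J -> X.
- Constant volume, constant temperature.
- The analysis sees a species whether free or bound.
- "The second partner" is J.
- An order is taken over about fifteen percent of the charge, up and down.

1. order of the initial rate in [Q], near the charge of the blue run, the rate being that where two percent of its Q are X (one fixed amount of X, the same in the runs compared)
2. order of the initial rate in [J], near the charge of the blue run, the rate being that where two percent of its Q are X
3. X in the grey run at 170 h, as a share of the Q charged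

But the early readings say little: blue's 0.0015 M at 6.8 h lies below the scatter of 0.002 M. So my own reckoning leans on the 170 h readings and goes to logarithms. The J slope, or apparent order, is the log10 of violet's reading over blue's, divided by the log10 of their J charges: 0.573. The scatter of those two readings allows about 0.139 either way. It is a slope of accumulated X, so it merely stands in for the order of a rate.

Red changes both charges, so the slope first lifts red's 0.0197 M to blue's J, giving 0.0231 M. Against blue's reading, that gives a Q slope of 0.747. Carried on to grey's J, the slope gives a share of 46.3 %.

The forecast says 1 in Q and 0.75 in J, the latter “perhaps less than 1 through partial saturation”, and 47 % for grey. Each stands above my figure.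

    Q ⇌ E + Z (0.1073 /h, 0.3744 /M/h)
    E + J → X (0.08532 /M/h)
    X → Qe (0.005580 /h)
    2 J ⇌ J2, settled at all times (24.60 /M)

The grey run gives 39.3 %, with orders of 0.69 in Q and 0.41 in J. Early on, violet's rate is 1.2 times blue's at equal X made. Used on red's early rate of 2.3 × 10⁻⁴ M/h, lifted to blue's J and held against blue's 5.3 × 10⁻⁴ M/h, the slope 0.573 gives a Q order of 0.729.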